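The numbers in the tables were generated by integration from invented constants.

In the midnight flask substrate outnumbers enzyme 1000 to one, so enzyme binding one substrate each can hold at most 0.100% of the charge, less than the 1 percentage point scatter of a reading. The catalyst therefore shows itself through the rate.

common to all: substrate 0.12 M

| charge | enzyme | remark |
|---|---|---|
| midnight | 0.12 mM | the very flask that is asked about, followed so far |
| dusk | 0.18 mM | run made earlier |
| flask | 0.12 mM |  |

| run | time / min | target / % | substrate / % |
|---|---|---|---|
| midnight | 4.00 | 1.2 | 97.9 |
| midnight | 8.00 | 4.8 | 94.3 |
| midnight | 12.0 | 6.2 | 93.1 |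
| midnight | 15.0 | 8.7 | 89.7 |
| dusk | 5.00 | 2.4 | 93.9 |
| dusk | 10.0 | 7.4 | 93.0 |
| dusk | 15.0 | 8.8 | 88.3 |
| dusk | 20.0 | 14.7 | 84.2 |

(readings scatter by 1 percentage point)

1. apparent order in enzyme when 5.0% of the substrate are converted (percent change of the rate of making target for one percent more enzyme charged)
2. factor on the rate of making target when 5.0% of the substrate are converted if enzyme is charged twice over

From the first minutes the target climbs along a line. Through the origin, the midnight flask makes 0.00553 min⁻¹ as a fraction of the charge, and the dusk flask 0.00683 min⁻¹. At its pace the midnight flask passes 5.0% conversion near 9.05 min. Dividing one rate by the other removes time: a rate ratio of 1.24 for 1.50 times the c(enzyme) reads as an order of 0.521, hence a factor of 1.44 on doubling. With 1 point scatter on a last midnight reading of 8.7%, this reading is loose.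

Suppose that, at one c(substrate), the rate follows the single forms of the catalyst while pairs grow as the square of those forms, each pair counted as the two enzymes it holds. The order is then the reciprocal of one plus the share held in pairs. Read backwards, the runs give 91.8% as the part of the catalyst held in pairs, the paired share, and with that scatter this too is a loose reading.

The forecast gives an order of 0.5 (0.2 to 0.85) and a factor of 1.41 (1.15 to 1.8), an order “which could suggest a dimer–monomer resting state or saturation”.

The flask gives an order of 0.79 and a factor of 1.69.

    substrate + enzyme ⇌ complex (K = 8.50 M⁻¹, k = 650 M⁻¹ s⁻¹)
    complex → enzyme + target (k = 0.250 s⁻¹)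
    2 complex ⇌ resting dimer, settled at all times (K = 8200 M⁻¹)

The paired share stands at 91.8% as a loose reading of the runs, the same rule applied to the flask's order gives 26.0%, and at 5.0% conversion in the flask the resting dimer, outside the working round, holds 26.0% of the catalyst. In this flask, binding at the charged substrate runs at 4700 min⁻¹ per enzyme, 313 times the 15 min⁻¹ of complex giving target. At 5.00 min complex and enzyme stand level, at 36.6% and 37.0%. At 50.0 min resting dimer holds 21.9%.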